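The seven-membered ring (C4–C5–C6–C7–C8–C9–C10; numbering below) is treated as a cyclopentane enlarged by the two-carbon unit C6–C7, so that its C5/C9 oxygenation is the 1,5-dicarbonyl retron of a de Mayo reaction. A cis-hydrindane 1,3-dione, in which one catalytic Diels–Alder reaction has set C3, C4 and C10, carries a 2-methylallyl group on a silicon tether at the C5 enol oxygen. Irradiation joins C5–C6 and C7–C8 in a single [2+2] event on the convex face and fixes the quaternary C6; strain-driven retro-aldol cleavage of C5–C8 then releases the cycloheptanedione. Enolate displacement C11→C5 closes the cyclobutane last.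

Key step: step 6

Numbering (ring carbons of the target, used for all intermediates): C1 = ketone carbon; C2 = CH2; C3 = CH(CH3); C4 and C11 = cyclobutane CH (C4 next to C3, C11 next to C1); C5 = cyclobutane CH bonded to C6; C6 = C(CH3)(CH2O); C7, C8 = CH2; C9 = CH–O; C10 = cyclobutane C(CH3). Faces of the seven-membered ring: β = the face that carries C3/C11 (concave in the bicyclic intermediates); α = the face of H-4 and CH3-10.

Remark: the enantiomer of the oxazaborolidinium catalyst in step 3 is chosen to give the (3aR,4R,7aS) adduct drawn.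

Step 1
Reactants: 1 (E)-pent-3-en-2-one
Product: 2 (E)-2-(triisopropylsilyloxy)penta-1,3-diene
Conditions: i-Pr3SiOTf, Et3N, Et2O, 0 → 23 °C
Reagents that add atoms: triisopropylsilyl trifluoromethanesulfonate, CC(C)[Si](C(C)C)(C(C)C)OS(=O)(=O)C(F)(F)F
Why: Silyl enol ether formation: the amine/silyl triflate pair enolises the methyl ketone at its α′-CH3 and O-silylates, giving the cross-conjugated 2-siloxy diene with the (E)-propenyl unit untouched; no stereocentre is formed.

Step 2
Reactants: 3 3-methylcyclopent-2-en-1-one
Product: 4 4-methylcyclopent-4-ene-1,3-dione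
Conditions: Pd(OH)2/C (5 mol %), t-BuOOH (5 equiv), K2CO3 (0.25 equiv), CH2Cl2, 23 °C
Reagents that add atoms: tert-butyl hydroperoxide, CC(C)(C)OO
Why: Palladium-catalysed peroxide γ-oxidation of an α,β-enone to the 1,4-enedione, which should attack the ring γ-CH2 in preference to the γ-CH3; no stereocentre is formed.

Step 3
Reactants: 2 (E)-2-(triisopropylsilyloxy)penta-1,3-diene, 4 4-methylcyclopent-4-ene-1,3-dione
Product: 6 (3aR,4R,7aS)-4,7a-dimethylhexahydroindane-1,3,6-trione (cis-fused; 4-CH3 trans to 7a-CH3), via silyl enol ether adduct 5 (not isolated)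
Conditions: 3,3-diphenyl-1-(2-methylphenyl)hexahydropyrrolo[1,2-c][1,3,2]oxazaborole protonated by (CF3SO2)2NH (20 mol %; enantiomer chosen for the configuration of 5), CH2Cl2, −78 → −40 °C; then 2 M aq. HCl, THF, 23 °C
Reagents that add atoms: none
Why: Enantioselective Diels–Alder reaction under cationic oxazaborolidine catalysis: the catalyst binds the carbonyl flanked by the vinylic C–H (future C5), so the nucleophilic CH2 terminus of the diene (C11) bonds to the methyl-bearing β-carbon (C10), the endo transition state of the (E)-diene places the C3 methyl trans to the angular C10 methyl on a cis ring fusion (C4), and the catalyst selects the enantioface; aqueous acid then hydrolyses the silyl enol ether to the C1 ketone.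

Step 4
Reactants: 6 (3aR,4R,7aS)-4,7a-dimethylhexahydroindane-1,3,6-trione
Product: 7 C1 ethylene ketal of 6 (6,6-ethylenedioxy-4,7a-dimethylhexahydroindane-1,3-dione; stereocentres as in 6)
Conditions: Me3SiOCH2CH2OSiMe3 (2.5 equiv), Me3SiOTf (5 mol %), CH2Cl2, −78 → −20 °C; aq. NaHCO3, then pH 5 buffer
Reagents that add atoms: 1,2-bis(trimethylsilyloxy)ethane, C[Si](C)(C)OCCO[Si](C)(C)C
Why: Noyori ketalisation: the saturated C1 ketone is converted into the dioxolane while the enolised 1,3-dione is only O-silylated transiently (a vinylogous ester carbonyl is not ketalised at low temperature) and is set free again on work-up; no stereocentre is touched.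

Step 5
Reactants: 7 C1 ethylene ketal of 6, 8 2-methylprop-2-en-1-ol
Product: 10 tethered siloxy enone (C5–O–Si(i-Pr)2–O–CH2C(CH3)=CH2 enol ether of 7; C8=C5 double bond; C9 ketone), via chlorosilane 9 (not isolated)
Conditions: 8, i-Pr2SiCl2, Et3N, CH2Cl2, −78 → 0 °C; then 7, Et3N, DMAP (cat.), 0 → 23 °C; filtered and used directly
Reagents that add atoms: dichlorodiisopropylsilane, CC(C)[Si](Cl)(Cl)C(C)C
Why: O-Silylation of the enolised 1,3-dione with the monoalkoxychlorosilane should occur at the less hindered C5 oxygen, remote from the quaternary C10 (the same preference as in enol-ether formation of 4,4-disubstituted cyclic 1,3-diones), leaving C9 as the enone carbonyl and placing the alkene four atoms from C5.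

Step 6
Reactants: 10 tethered siloxy enone
Product: 13 cis-fused bicyclo[5.4.0]undecane-5,9-dione (C1 dioxolane; C6 with CH3 α and CH2OH β; 3-CH3 cis to C5; H-4 and 10-CH3 α), via photoadduct 11 (not isolated), via cyclobutanol 12 (not isolated)
Conditions: hν (Hg lamp, Pyrex, λ > 300 nm), degassed MeCN (5 mM), 0 °C; then Bu4NF, AcOH (1:1), THF, 0 °C
Reagents that add atoms: none
Why: Excitation of the 3-siloxy enone gives its triplet, whose β-carbon C5 bonds to the internal alkene carbon C6 (6-exo-trig, closing the 1,3-dioxa-2-silinane), and the 1,4-biradical collapses by C7–C8 bonding to the cis-fused cyclobutane 11; fluoride then frees the tertiary C5 cyclobutanol 12, which undergoes retro-aldol cleavage of the strained C5–C8 bond to the seven-membered 1,5-diketone. The closest known reaction types are the de Mayo reaction of enolised 1,3-diones and the silicon-tethered intramolecular enone–alkene [2+2] photocycloaddition. The cyclobutane is closed by radical recombination after the 6-exo first bond, and the seven-membered ring is not closed but uncovered by fragmentation of the bond shared by the four- and five-membered rings. The new quaternary stereocentre C6 is controlled by the tether (CH2O must be cis to the C5 oxygen on the cyclobutane) together with approach on the convex face of the cis-hydrindane, anti to the six-membered ring; the C5 and C8 centres of 11 are destroyed again. The step needs head-to-tail regiochemistry (C6 to C5, C7 to C8) and one enone face: the four-atom O–Si–O–CH2 tether enforces the former (a crossed adduct would need a seven-membered ring), and shielding of the concave face by C3 and its methyl group secures the latter.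

Step 7
Reactants: 13 cis-fused bicyclo[5.4.0]undecane-5,9-dione
Product: 14 5α-hydroxy-9-ketone diol (C5–OH trans to the C6 CH2OH; other centres as in 13)
Conditions: Me4NBH(OAc)3, MeCN/AcOH (1:1), −30 → 0 °C
Reagents that add atoms: none
Why: Evans–Saksena hydroxyl-directed reduction: the triacetoxyborohydride exchanges onto the C6 CH2OH and delivers hydride intramolecularly to the β-face of the C5 ketone, giving the 5α-alcohol (anti-1,3-diol, OH trans to CH2OH), while the C9 ketone, which has no β-hydroxyl, is not reduced.

Step 8
Reactants: 14 5α-hydroxy-9-ketone diol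
Product: 15 primary tert-butyldimethylsilyl ether of 14 (C6–CH2OTBS; C5–OH free)
Conditions: t-BuMe2SiCl, imidazole, DMF, 0 °C
Reagents that add atoms: tert-butyldimethylsilyl chloride, CC(C)(C)[Si](C)(C)Cl
Why: Selective silylation of the primary alcohol; the C5 hydroxyl, flanked by the quaternary C6 and the ring-fusion carbon C4, should not react.

Step 9
Reactants: 15 primary silyl ether
Product: 16 5α-methanesulfonate of 15
Conditions: MsCl, Et3N, CH2Cl2, −10 → 0 °C
Reagents that add atoms: methanesulfonyl chloride, CS(=O)(=O)Cl
Why: Sulfonylation via sulfene, which is small enough to reach the hindered secondary C5 hydroxyl, with retention at C5.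

Step 10
Reactants: 16 5α-methanesulfonate
Product: 17 (9R)-9β-alcohol (C9–OH cis to the C6 CH2O group; 5α-OMs; C1 dioxolane)
Conditions: (S)-2-methyl-CBS-oxazaborolidine (0.5 equiv), BH3·SMe2, THF, −20 → 0 °C; MeOH quench
Reagents that add atoms: none
Why: Corey–Bakshi–Shibata reduction: reagent control (quaternary C10 as the large and C8H2 as the small ketone substituent with the (S)-catalyst) and substrate control (hydride on the convex α-face, away from C11) should both give the (9R)-alcohol with the oxygen on the β-face.

Step 11
Reactants: 17 (9R)-9β-alcohol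
Product: 18 9β-tert-butyldimethylsilyl ether of 17
Conditions: t-BuMe2SiOTf, 2,6-lutidine, CH2Cl2, −78 → 0 °C
Reagents that add atoms: tert-butyldimethylsilyl trifluoromethanesulfonate, CC(C)(C)[Si](C)(C)OS(=O)(=O)C(F)(F)F
Why: Silyl triflate/lutidine silylation of the hindered secondary alcohol, needed so that no C9 alkoxide can displace the C5 mesylate in step 13.

Step 12
Reactants: 18 bis-silyl ether mesylate ketal
Product: 19 C1 ketone (cis-fused bicyclo[5.4.0]undecan-1-one with 5α-OMs, 9β-OTBS, C6–CH2OTBS)
Conditions: PPTS, acetone/H2O (10:1), 40 °C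
Reagents that add atoms: water, O
Why: Mild acid-catalysed ketal hydrolysis liberates the C1 ketone; the silyl ethers and the neopentyl-type mesylate should survive.

Step 13
Reactants: 19 keto mesylate
Product: 20 bis-silyl longipinan-1-one (9β-OTBS, C6–CH2OTBS; cyclobutane C4–C5–C11–C10 closed)
Conditions: KOt-Bu, t-BuOH/THF (1:1), 23 → 50 °C
Reagents that add atoms: none
Why: Intramolecular enolate alkylation (4-exo-tet): in the chair with C5 axial on C4 the C5–OMs bond lies anti to C4–C10 so that only the C11 enolate (not C2 or oxygen) can reach its backside, no anti-periplanar β-hydrogen is available for elimination, and inversion at C5 closes the bicyclo[3.1.1]heptanone with the configurations of C5 and C11 dictated by the ring system.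

Step 14
Reactants: 20 bis-silyl longipinan-1-one
Product: 21 9β-hydroxy-6-(hydroxymethyl)longipinan-1-one (diol)
Conditions: HF·pyridine, THF/pyridine, 0 → 23 °C
Reagents that add atoms: none
Why: Fluoride cleavage of both silyl ethers under buffered conditions; the hydroxyls are γ and δ to the ketone, so no retro-aldol cleavage is possible.

Step 15
Reactants: 21 diol, 22 (E)-2-methylbut-2-enoyl chloride (tigloyl chloride)
Product: 23 primary tiglate (C6–CH2O-tigloyl; 9β-OH free)
Conditions: pyridine, CH2Cl2, −20 → 0 °C
Reagents that add atoms: none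
Why: Acylation of the primary alcohol with the acid chloride at low temperature; the neopentyl secondary C9 hydroxyl reacts much more slowly and the (E)-geometry of the tiglate is not at risk.

Step 16
Reactants: 23 primary tiglate, 24 (Z)-2-methylbut-2-enoic acid (angelic acid)
Product: 26 CNP0276938.2 (target), via mixed anhydride 25 (not isolated)
Conditions: 24, 2,4,6-trichlorobenzoyl chloride, Et3N, toluene, 23 °C; then 23, toluene, 80 °C (no DMAP)
Reagents that add atoms: none
Why: Yamaguchi-type esterification through the mixed 2,4,6-trichlorobenzoic anhydride, the established way to acylate hindered secondary alcohols with angelic acid without (Z)→(E) isomerisation; C9 keeps its configuration.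

Compound list
1 | (E)-pent-3-en-2-one | C/C=C/C(C)=O | starting material
2 | (E)-2-(triisopropylsilyloxy)penta-1,3-diene | C/C=C/C(=C)O[Si](C(C)C)(C(C)C)C(C)C | intermediate
3 | 3-methylcyclopent-2-en-1-one | CC1=CC(=O)CC1 | starting material
4 | 4-methylcyclopent-4-ene-1,3-dione | CC1=CC(=O)CC1=O | intermediate
5 | (3aR,4R,7aS)-4,7a-dimethyl-6-(triisopropylsilyloxy)-3a,4,7,7a-tetrahydroindene-1,3-dione (cis-fused Diels–Alder adduct) | O=C1CC(=O)[C@@H]2[C@H](C)C=C(O[Si](C(C)C)(C(C)C)C(C)C)C[C@]12C | intermediate (not isolated)
6 | (3aR,4R,7aS)-4,7a-dimethylhexahydroindane-1,3,6-trione (cis-fused; 4-CH3 trans to 7a-CH3) | O=C1CC(=O)[C@@H]2[C@H](C)CC(=O)C[C@]12C | intermediate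
7 | C1 ethylene ketal of 6 (6,6-ethylenedioxy-4,7a-dimethylhexahydroindane-1,3-dione) | O=C1CC(=O)[C@@H]2[C@H](C)CC3(OCCO3)C[C@]12C | intermediate
8 | 2-methylprop-2-en-1-ol | CC(=C)CO | starting material
9 | chloro(diisopropyl)(2-methylallyloxy)silane | CC(=C)CO[Si](Cl)(C(C)C)C(C)C | intermediate (not isolated)
10 | tethered siloxy enone: C5–O–Si(i-Pr)2–O–CH2C(CH3)=CH2 enol ether of 7 (C8=C5, C9 ketone) | O=C1C=C(O[Si](C(C)C)(C(C)C)OCC(C)=C)[C@@H]2[C@H](C)CC3(OCCO3)C[C@]12C | intermediate
11 | photoadduct: cyclobutane C5–C6–C7–C8 cis-fused to the five-membered ring on the face of H-4/CH3-10; 1,3-dioxa-2-silinane C5–O–Si–O–CH2–C6; C6 methyl endo | O=C1[C@H]2C[C@]3(C)CO[Si](C(C)C)(C(C)C)O[C@]23[C@@H]4[C@H](C)CC5(OCCO5)C[C@]14C | intermediate (not isolated)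
12 | desilylated photoadduct: tertiary C5 cyclobutanol with C6 CH2OH cis to the C5 hydroxyl | O=C1[C@H]2C[C@](C)(CO)[C@@]2(O)[C@@H]3[C@H](C)CC4(OCCO4)C[C@]13C | intermediate (not isolated)
13 | cis-fused bicyclo[5.4.0]undecane-5,9-dione, C1 dioxolane, C6 CH3 (α) and CH2OH (β), 3-CH3 cis to C5, H-4 and 10-CH3 α | O=C1CC[C@](C)(CO)C(=O)[C@@H]2[C@H](C)CC3(OCCO3)C[C@]12C | intermediate
14 | 5α-hydroxy derivative of 13 (C5–OH trans to C6 CH2OH; C9 ketone) | O=C1CC[C@](C)(CO)[C@@H](O)[C@@H]2[C@H](C)CC3(OCCO3)C[C@]12C | intermediate
15 | primary TBS ether of 14 | O=C1CC[C@](C)(CO[Si](C)(C)C(C)(C)C)[C@@H](O)[C@@H]2[C@H](C)CC3(OCCO3)C[C@]12C | intermediate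
16 | 5α-methanesulfonate of 15 | O=C1CC[C@](C)(CO[Si](C)(C)C(C)(C)C)[C@@H](OS(C)(=O)=O)[C@@H]2[C@H](C)CC3(OCCO3)C[C@]12C | intermediate
17 | (9R)-9β-alcohol of 16 (C9–OH cis to C6 CH2O) | O[C@@H]1CC[C@](C)(CO[Si](C)(C)C(C)(C)C)[C@@H](OS(C)(=O)=O)[C@@H]2[C@H](C)CC3(OCCO3)C[C@]12C | intermediate
18 | 9β-TBS ether of 17 | CC(C)(C)[Si](C)(C)O[C@@H]1CC[C@](C)(CO[Si](C)(C)C(C)(C)C)[C@@H](OS(C)(=O)=O)[C@@H]2[C@H](C)CC3(OCCO3)C[C@]12C | intermediate
19 | C1 ketone from 18 (keto mesylate) | CC(C)(C)[Si](C)(C)O[C@@H]1CC[C@](C)(CO[Si](C)(C)C(C)(C)C)[C@@H](OS(C)(=O)=O)[C@@H]2[C@H](C)CC(=O)C[C@]12C | intermediate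
20 | 9β-(TBS-oxy)-6-(TBS-oxymethyl)longipinan-1-one | CC(C)(C)[Si](C)(C)O[C@@H]1CC[C@](C)(CO[Si](C)(C)C(C)(C)C)[C@H]2[C@@H]3[C@H](C)CC(=O)[C@H]2[C@@]31C | intermediate
21 | 9β-hydroxy-6-(hydroxymethyl)longipinan-1-one | O[C@@H]1CC[C@](C)(CO)[C@H]2[C@@H]3[C@H](C)CC(=O)[C@H]2[C@@]31C | intermediate
22 | (E)-2-methylbut-2-enoyl chloride (tigloyl chloride) | C/C=C(\C)C(Cl)=O | starting material
23 | 9β-hydroxy-6-(tigloyloxymethyl)longipinan-1-one | O[C@@H]1CC[C@](C)(COC(=O)/C(C)=C/C)[C@H]2[C@@H]3[C@H](C)CC(=O)[C@H]2[C@@]31C | intermediate
24 | (Z)-2-methylbut-2-enoic acid (angelic acid) | C/C=C(/C)C(=O)O | starting material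
25 | angelic 2,4,6-trichlorobenzoic anhydride | C/C=C(/C)C(=O)OC(=O)c1c(Cl)cc(Cl)cc1Cl | intermediate (not isolated)
26 | CNP0276938.2: (3R,4S,5S,6S,9R,10R,11R)-9-angeloyloxy-6-(tigloyloxymethyl)-3,6,10-trimethyl longipinan-1-one (ring numbering above) | C/C=C(/C)C(=O)O[C@@H]1CC[C@](C)(COC(=O)/C(C)=C/C)[C@H]2[C@@H]3[C@H](C)CC(=O)[C@H]2[C@@]31C | target

Total step count: 16. Longest linear sequence: 15 steps (3 → 26; step 1 prepares the diene separately).

Steps most likely to fail

Step 13 (cyclobutane closure). Backside displacement at C5, which is flanked by the quaternary C6 and the ring-fusion carbon C4, may be slower than attack of the base on the sulfonate or than O-alkylation of the ambident mono-enolate. No different bond construction for C5–C11 was found, so the fallback changes the nucleophile from an equilibrating mono-enolate to a blocked dianion; it still relies on displacement at C5 and exposes the mesylate to a strong amide base. It sets out from 19 and comes back at 20. Compound 19 is formylated at the less hindered C2 (HCO2Et, NaH, THF) to the C2-hydroxymethylene ketone F1. A second deprotonation (LiN(i-Pr)2, THF/HMPA, −78 → 0 °C) gives the dianion, whose α′-carbanion C11 is a regiodefined, much stronger and purely carbon nucleophile. This should close the C5–C11 bond to the hydroxymethylene longipinanone F2. Retro-Claisen deformylation (K2CO3, MeOH, 23 °C) returns 20.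

Step 6 (key step). The vinylogous silyl ester may hydrolyse or migrate between the two dione oxygens before it is excited, or cycloaddition may occur in part on the concave face. The fallback gives up the tether for a classical intermolecular de Mayo reaction; it sets out from 7 and comes back at 13. Compound 7 is O-acetylated at the C5 enol oxygen (AcCl, pyridine, CH2Cl2) to the 3-acetoxy enone F3. Irradiation (Pyrex, MeCN) with excess 2-methylallyl acetate should give the head-to-tail photoadduct diacetate F4 together with its C6 epimer F5, which is removed by chromatography; C6 is then no longer controlled by the substrate. K2CO3/MeOH cleaves both acetates of F4, and the liberated cyclobutanol fragments to 13.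

Step 3 (asymmetric Diels–Alder reaction). The acidic methylene of the enedione and the enolic product may bind or protonate the catalyst, leading to low conversion or low enantioselection. The fallback replaces catalysis by resolution; it sets out from 2 and 4 and comes back at 6. BF3·OEt2-promoted cycloaddition (CH2Cl2, −78 °C; same regiochemistry through coordination at the less hindered carbonyl) and acid hydrolysis give the racemate, that is 6 together with its enantiomer F6. The vinylogous acid is resolved with enantiopure 1-phenylethylamine: the salt of 6, F7, is to be crystallised (the hand of the amine being chosen by trial to make this pairing the less soluble one), while the salt of the enantiomer, F8, stays in the mother liquor. Acidification of F7 (1 M HCl) returns 6.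

Further compounds
F1 | step 13 | C2-hydroxymethylene derivative of keto mesylate 19 (chelated enol) | CC(C)(C)[Si](C)(C)O[C@@H]1CC[C@](C)(CO[Si](C)(C)C(C)(C)C)[C@@H](OS(C)(=O)=O)[C@@H]2[C@H](C)/C(=C/O)C(=O)C[C@]12C
F2 | step 13 | C2-hydroxymethylene derivative of longipinanone 20 | CC(C)(C)[Si](C)(C)O[C@@H]1CC[C@](C)(CO[Si](C)(C)C(C)(C)C)[C@H]2[C@@H]3[C@H](C)/C(=C/O)C(=O)[C@H]2[C@@]31C
F3 | step 6 | C5 enol acetate of 7 (3-acetoxy enone) | O=C1C=C(OC(C)=O)[C@@H]2[C@H](C)CC3(OCCO3)C[C@]12C
F4 | step 6 | intermolecular photoadduct diacetate (C6 CH2OAc cis to C5–OAc; cyclobutane on the face of H-4/CH3-10) | O=C1[C@H]2C[C@](C)(COC(C)=O)[C@@]2(OC(C)=O)[C@@H]3[C@H](C)CC4(OCCO4)C[C@]13C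
F5 | step 6 | C6 epimer of F4 | O=C1[C@H]2C[C@@](C)(COC(C)=O)[C@@]2(OC(C)=O)[C@@H]3[C@H](C)CC4(OCCO4)C[C@]13C
F6 | step 3 | (3aS,4S,7aR)-4,7a-dimethylhexahydroindane-1,3,6-trione (enantiomer of 6) | O=C1CC(=O)[C@H]2[C@@H](C)CC(=O)C[C@@]12C
F7 | step 3 | 1-phenylethylammonium enolate of 6 (one amine enantiomer, drawn without its configuration here and in F8) | O=C1C=C([O-])[C@@H]2[C@H](C)CC(=O)C[C@]12C.CC([NH3+])c1ccccc1
F8 | step 3 | 1-phenylethylammonium enolate of F6 | O=C1C=C([O-])[C@H]2[C@@H](C)CC(=O)C[C@@]12C.CC([NH3+])c1ccccc1
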